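**Retrosynthetic overview** (p-menthane numbering: C1 = CBr(CH3), C2 = CHBr, C3, C4 = CH, C5, C6 in the ring; C8 = side-chain CBr, C9 = CH2Br)

1. The target is a (4R)-p-menth-1-ene with an (8R)-8,9-dibromide, after trans-diaxial Br2 addition to C1=C2. C8–Br is traced to a tertiary carbinol bearing C9–Br (retention through a bromonium ion), then to an 8,9-oxirane, then to a C8 methyl ketone (catalytic asymmetric CH2 transfer).
2. In the ring, C2–C3 and C1–C6 are cut together: C3–C4–C5–C6 comes from cyclobutanone 1 (C6 is its carbonyl carbon, its ring bond C3–C6 is the one broken), and C1–C2 with the C1 methyl comes from silyl alkyne 2.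
3. Enabling feature: the ring arc C3–C4–C5–C6 holds three plain CH2 groups around the single methine C4, opposite the only functionalised pair C1/C2 (a vicinal trans-dibromide, i.e. a masked alkene, i.e. an alkyne). Closing C3 onto C6 gives a 3-substituted cyclobutanone with a mirror plane through C4 and C6, so one catalyst-controlled C–C cleavage sets C4.
4. The C6 carbonyl and the C2 silyl group are traceless: tosylhydrazone reduction with 1,3-transposition gives an allylsilane, and SE2′ protodesilylation returns the double bond to C1=C2 with C6 as CH2.
5. Ring order: only the six-membered ring is built (step 1, by two-carbon expansion of the four-membered ring); the C8/C9 oxirane of steps 6–7 is a temporary ring.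

Key step: step 1

Assumption: the sense of induction of the chiral ligand in step 6 is taken as written (CH2 transfer to the Si face of the C8 carbonyl); if it proves opposite, the mirror-image ligand is used without other change. In step 1 the enantiomer of the ligand is chosen so that C4 is R.

**Step 1**
Reactants: 1 methyl 3-oxocyclobutane-1-carboxylate; 2 1-(trimethylsilyl)propyne
Product: 3 methyl (R)-4-methyl-5-oxo-3-(trimethylsilyl)cyclohex-3-ene-1-carboxylate
Conditions: Ni(cod)2 (10 mol%), BINOL-derived phosphoramidite with N,N-bis(1-phenylethyl) group (20 mol%; all-like diastereomer, enantiomer giving (R)-3), toluene, 80 °C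
Reagents that add atoms: 2, 1-(trimethylsilyl)propyne, CC#C[Si](C)(C)C
Why: Proposed new method: oxidative cyclisation of the strained C6 carbonyl of 1 with alkyne 2 on zerovalent nickel should give a spiro oxanickelacyclopentene in which the new C6–C1 bond is at the methyl-bearing alkyne carbon and the silyl-bearing carbon is on nickel, after which strain-releasing β-carbon elimination of one C(=O)–CH2 bond gives a seven-membered acyl nickelacycle and C(sp3)–C(sp2) reductive elimination forms the C3–C2 bond. The closest known reaction type is the racemic nickel/trialkylphosphine-catalysed intermolecular insertion of internal alkynes into the acyl–carbon bond of 3-substituted cyclobutanones, and enantiotopic C–C bond selection in such cyclobutanones is known for intramolecular alkene insertions with chiral ligands on nickel and rhodium; what is new is chiral-ligand control in the intermolecular alkyne case. The six-membered ring is closed by reductive elimination from the seven-membered metallacycle, a net two-carbon ring expansion (formal [4+2]) of the four-membered ring. The single new stereocentre C4 is set by the phosphoramidite ligand, which decides which of the two enantiotopic C6–CH2 bonds migrates to nickel. The step needs alkyne regioselectivity, which the SiMe3 group secures by taking the position on nickel and hence on C2, and chemoselectivity for the ring ketone over the ester, which ring strain secures.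

**Step 2**
Reactants: 3 methyl (R)-4-methyl-5-oxo-3-(trimethylsilyl)cyclohex-3-ene-1-carboxylate
Product: 4 methyl (R,E)-4-methyl-5-[2-(4-methylbenzenesulfonyl)hydrazinylidene]-3-(trimethylsilyl)cyclohex-3-ene-1-carboxylate
Conditions: TsNHNH2, AcOH (cat.), EtOH, 50 °C
Reagents that add atoms: 4-methylbenzenesulfonohydrazide, Cc1ccc(cc1)S(=O)(=O)NN
Why: Acid-catalysed hydrazone formation at the only ketone should tolerate the flanking methyl and silyl groups, leaves the ester, the vinylsilane and C4 untouched, and should give the E hydrazone with the sulfonamide turned away from C1.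

**Step 3**
Reactants: 4 methyl (R,E)-4-methyl-5-[2-(4-methylbenzenesulfonyl)hydrazinylidene]-3-(trimethylsilyl)cyclohex-3-ene-1-carboxylate
Product: 7 methyl (1R,5S)-4-methyl-5-(trimethylsilyl)cyclohex-3-ene-1-carboxylate, via N-boryl hydrazine 5 (not isolated), via allylic diazene 6 (not isolated)
Conditions: catecholborane, CHCl3, 0 °C; then NaOAc·3H2O, reflux
Reagents that add atoms: none
Why: This is the alkene-transposing catecholborane reduction of an enone tosylhydrazone, in which hydride adds to C6, acetate releases sulfinate to give diazene 6, and retro-ene loss of N2 puts hydrogen on C2 and the double bond at C6=C1, turning the vinylsilane into an allylsilane; the C2 stereocentre (hydrogen delivered on the diazene face, expected cis to the ester) is of no consequence because step 4 destroys it.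

**Step 4**
Reactants: 7 methyl (1R,5S)-4-methyl-5-(trimethylsilyl)cyclohex-3-ene-1-carboxylate
Product: 8 methyl (R)-4-methylcyclohex-3-ene-1-carboxylate
Conditions: CF3CO2H, CH2Cl2, 0 °C
Reagents that add atoms: none
Why: SE2′ protodesilylation of the allylsilane should protonate C6 to give the tertiary, β-silyl-stabilised C1 cation, and loss of the silyl group returns the double bond regiospecifically to C1=C2, so C6 ends as CH2 and the sense of the C4 stereocentre is kept.

**Step 5**
Reactants: 8 methyl (R)-4-methylcyclohex-3-ene-1-carboxylate
Product: 10 1-[(R)-4-methylcyclohex-3-en-1-yl]ethan-1-one, via Weinreb amide 9 (not isolated)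
Conditions: MeNH(OMe)·HCl, i-PrMgCl, THF, −20 °C; then MeMgBr, −20 to 0 °C; aq. NH4Cl
Reagents that add atoms: methylmagnesium bromide, C[Mg]Br; N,O-dimethylhydroxylamine hydrochloride, CNOC.Cl (its atoms are in 9 only)
Why: In this one-flask Weinreb ketone synthesis the magnesium amide converts the ester into amide 9, whose chelated adduct with MeMgBr stops at the ketone stage, and the tertiary C4–H is not expected to be removed under these conditions.

**Step 6**
Reactants: 10 1-[(R)-4-methylcyclohex-3-en-1-yl]ethan-1-one
Product: 11 (R)-2-methyl-2-[(R)-4-methylcyclohex-3-en-1-yl]oxirane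
Conditions: Me3S(O)I, NaH, THF; then 10, LaLi3[(R)-binaphthoxide]3 (5 mol%), [2,4,6-(MeO)3C6H2]3P=O (5 mol%), 5 Å MS, THF, rt
Reagents that add atoms: trimethylsulfoxonium iodide, C[S+](C)(C)=O.[I-]
Why: Catalytic asymmetric Corey–Chaykovsky epoxidation of a methyl ketone with the lanthanum–lithium binaphthoxide/phosphine oxide system should distinguish methyl from the branched ring substituent and deliver CH2 to the Si face of the C8 carbonyl, setting C8 as R under catalyst control, while the isolated ring alkene does not react with the sulfoxonium ylide.

**Step 7**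
Reactants: 11 (R)-2-methyl-2-[(R)-4-methylcyclohex-3-en-1-yl]oxirane
Product: 12 (R)-1-bromo-2-[(R)-4-methylcyclohex-3-en-1-yl]propan-2-ol
Conditions: Li2NiBr4, THF, 0 °C to rt; pH 7 buffer
Reagents that add atoms: dilithium tetrabromonickelate, [Li+].[Li+].Br[Ni-2](Br)(Br)Br
Why: SN2 opening of the 2,2-disubstituted oxirane by soft bromide should occur at the primary carbon C9, so the C8–O bond and the 8R configuration are untouched.

**Step 8**
Reactants: 12 (R)-1-bromo-2-[(R)-4-methylcyclohex-3-en-1-yl]propan-2-ol
Product: 13 (R)-1-bromo-2-[(1R,3S,4S)-3,4-dibromo-4-methylcyclohexyl]propan-2-ol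
Conditions: Br2, CH2Cl2, −78 °C
Reagents that add atoms: bromine, BrBr
Why: Anti addition of bromine through a bromonium ion that opens trans-diaxially (Fürst–Plattner rule) by bromide attack at the tertiary C1, on the half-chair that keeps the C4 side chain equatorial, should set C1 and C2 (both S) in one event by substrate control from C4, with bromide outcompeting the hindered tertiary hydroxyl.

**Step 9**
Reactants: 13 (R)-1-bromo-2-[(1R,3S,4S)-3,4-dibromo-4-methylcyclohexyl]propan-2-ol
Product: 14 (1S,2S,4R)-1,2-dibromo-4-[(R)-1,2-dibromopropan-2-yl]-1-methylcyclohexane (target)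
Conditions: HBr (33 wt% in AcOH), CH2Cl2, 0 °C to rt
Reagents that add atoms: hydrogen bromide, Br
Why: In this substitution with neighbouring-group participation the C9 bromine displaces the protonated tertiary hydroxyl from the rear to give a bromonium ion, which bromide should open at the tertiary C8 from the face the oxygen left, so two inversions give net retention and the 8R bromide, while the ring C–Br bonds are stable to HBr.

**Compound list**

1 | methyl 3-oxocyclobutane-1-carboxylate | COC(=O)C1CC(=O)C1 | starting material
2 | 1-(trimethylsilyl)propyne | CC#C[Si](C)(C)C | starting material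
3 | methyl (R)-4-methyl-5-oxo-3-(trimethylsilyl)cyclohex-3-ene-1-carboxylate | COC(=O)[C@@H]1CC(=O)C(C)=C([Si](C)(C)C)C1 | intermediate
4 | methyl (R,E)-4-methyl-5-[2-(4-methylbenzenesulfonyl)hydrazinylidene]-3-(trimethylsilyl)cyclohex-3-ene-1-carboxylate | COC(=O)[C@@H]1C/C(=N\NS(=O)(=O)c2ccc(C)cc2)C(C)=C([Si](C)(C)C)C1 | intermediate
5 | methyl (1R,5S)-5-[1-(1,3,2-benzodioxaborol-2-yl)-2-(4-methylbenzenesulfonyl)hydrazinyl]-4-methyl-3-(trimethylsilyl)cyclohex-3-ene-1-carboxylate | COC(=O)[C@@H]1C[C@H](N(NS(=O)(=O)c2ccc(C)cc2)B2Oc3ccccc3O2)C(C)=C([Si](C)(C)C)C1 | intermediate (not isolated)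
6 | methyl (1R,5S)-5-diazenyl-4-methyl-3-(trimethylsilyl)cyclohex-3-ene-1-carboxylate | COC(=O)[C@@H]1C[C@H](N=N)C(C)=C([Si](C)(C)C)C1 | intermediate (not isolated)
7 | methyl (1R,5S)-4-methyl-5-(trimethylsilyl)cyclohex-3-ene-1-carboxylate | COC(=O)[C@@H]1CC=C(C)[C@@H]([Si](C)(C)C)C1 | intermediate
8 | methyl (R)-4-methylcyclohex-3-ene-1-carboxylate | COC(=O)[C@@H]1CCC(C)=CC1 | intermediate
9 | (R)-N-methoxy-N,4-dimethylcyclohex-3-ene-1-carboxamide | CON(C)C(=O)[C@@H]1CCC(C)=CC1 | intermediate (not isolated)
10 | 1-[(R)-4-methylcyclohex-3-en-1-yl]ethan-1-one | CC(=O)[C@@H]1CCC(C)=CC1 | intermediate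
11 | (R)-2-methyl-2-[(R)-4-methylcyclohex-3-en-1-yl]oxirane | C[C@]1(CO1)[C@@H]2CCC(C)=CC2 | intermediate
12 | (R)-1-bromo-2-[(R)-4-methylcyclohex-3-en-1-yl]propan-2-ol | C[C@](O)(CBr)[C@@H]1CCC(C)=CC1 | intermediate
13 | (R)-1-bromo-2-[(1R,3S,4S)-3,4-dibromo-4-methylcyclohexyl]propan-2-ol | C[C@](O)(CBr)[C@@H]1CC[C@](C)(Br)[C@@H](Br)C1 | intermediate
14 | (1S,2S,4R)-1,2-dibromo-4-[(R)-1,2-dibromopropan-2-yl]-1-methylcyclohexane | C[C@](Br)(CBr)[C@@H]1CC[C@](C)(Br)[C@@H](Br)C1 | target

**Step count:** 9 steps in total; the longest linear sequence is 9 steps (1 to 14).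

**Steps most likely to fail**

- **Step 1 (Proposed new method).** The ligand may discriminate poorly between the two enantiotopic ring bonds in the β-carbon elimination, or alkyne oligomerisation may compete. The fallback uses known chemistry and sets out from 1 and 2. The same insertion with the established achiral catalyst (Ni(cod)2, PCy3, toluene, 100 °C) should give racemic methyl 4-methyl-5-oxo-3-(trimethylsilyl)cyclohex-3-ene-1-carboxylate F1. Hydrolysis with LiOH in THF/H2O should give the racemic acid F2. Crystallisation with 1-phenylethylamine of the required handedness (to be confirmed by trial) should give the less soluble 1-phenylethylammonium salt of the (R)-acid F3. Acidification should free (R)-4-methyl-5-oxo-3-(trimethylsilyl)cyclohex-3-ene-1-carboxylic acid F4, and methylation with TMSCHN2 in MeOH/toluene comes back to the route at 3.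

- **Step 9.** The bromonium ion may open to a free β-bromo cation, or bromide may attack C9 instead of C8; either erodes the configuration at C8, and E1 elimination may also compete. The fallback sets out from 10 and gives up catalyst control at C8 for a physical separation. Wittig methylenation (Ph3P=CH2, THF) should give (R)-limonene F7. Exhaustive bromination (Br2, 2 equiv, CH2Cl2, −20 °C) should then give the target together with its 8S epimer, (1S,2S,4R)-1,2-dibromo-4-[(S)-1,2-dibromopropan-2-yl]-1-methylcyclohexane F8. The two are separated by fractional crystallisation or chromatography, which comes back to the route at 14.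

- **Step 6.** The α-branched ketone may enolise under the basic ylide and catalyst, with loss of configuration at C4, or facial control at C8 may be weak. The fallback sets out from 10. Dimethylsulfonium methylide (Me3SI, KHMDS, THF, −20 °C), which adds faster, at lower temperature and without a basic catalyst, should give 2-methyl-2-[(R)-4-methylcyclohex-3-en-1-yl]oxirane F5 as both C8 epimers. Kinetic resolution by (salen)CrN3-catalysed azidolysis (TMSN3, i-PrOH), with the catalyst antipode that consumes the 8S epimer, should turn that epimer into (S)-1-azido-2-[(R)-4-methylcyclohex-3-en-1-yl]propan-2-ol F6. The 8R oxirane is left unchanged, which comes back to the route at 11.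

**Further compounds**

F1 | step 1 | methyl 4-methyl-5-oxo-3-(trimethylsilyl)cyclohex-3-ene-1-carboxylate (racemic) | COC(=O)C1CC(=O)C(C)=C([Si](C)(C)C)C1
F2 | step 1 | 4-methyl-5-oxo-3-(trimethylsilyl)cyclohex-3-ene-1-carboxylic acid (racemic) | OC(=O)C1CC(=O)C(C)=C([Si](C)(C)C)C1
F3 | step 1 | 1-phenylethylammonium (R)-4-methyl-5-oxo-3-(trimethylsilyl)cyclohex-3-ene-1-carboxylate (one enantiomer of the amine, drawn without its configuration) | CC([NH3+])c1ccccc1.[O-]C(=O)[C@@H]1CC(=O)C(C)=C([Si](C)(C)C)C1
F4 | step 1 | (R)-4-methyl-5-oxo-3-(trimethylsilyl)cyclohex-3-ene-1-carboxylic acid | OC(=O)[C@@H]1CC(=O)C(C)=C([Si](C)(C)C)C1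
F5 | step 6 | 2-methyl-2-[(R)-4-methylcyclohex-3-en-1-yl]oxirane (both C8 epimers) | CC1(CO1)[C@@H]2CCC(C)=CC2
F6 | step 6 | (S)-1-azido-2-[(R)-4-methylcyclohex-3-en-1-yl]propan-2-ol | C[C@@](O)(CN=[N+]=[N-])[C@@H]1CCC(C)=CC1
F7 | step 9 | (R)-limonene | CC(=C)[C@@H]1CCC(C)=CC1
F8 | step 9 | (1S,2S,4R)-1,2-dibromo-4-[(S)-1,2-dibromopropan-2-yl]-1-methylcyclohexane | C[C@@](Br)(CBr)[C@@H]1CC[C@](C)(Br)[C@@H](Br)C1
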